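## Structural features

The target is a 3-arylcoumarin: a benzo ring (ring A) fused to a 2-pyranone ring, with a 2,4-dihydroxyphenyl ring (ring B) joined to C3 by a single C–C bond. Ring A carries a methoxy group at C5, a free hydroxyl at C7 and a 2-methylbut-3-en-2-yl (1,1-dimethylallyl) group at C8, whose quaternary carbon is wedged between C7–OH and the ring oxygen O1. There is no stereocentre in the target, so no stereocentres stand next to each other; the only stereogenic atoms on the route are transient (the hemiacetal carbon of a lactol and the sp3 carbon of a Claisen dienone). The fragile parts are the ortho-(1,1-dimethylallyl)phenol (strong acid closes it to a dihydrobenzofuran, hydrogenation saturates it), the electron-rich phenols (oxidative coupling) and the lactone (opens in hot alkali). The real difficulty is regiochemical: a tertiary allyl group must sit on the most crowded carbon of a 1,3,5-trioxygenated ring, and the aryl-bearing three-carbon unit must be attached to the correct neighbouring carbon without strong acid. The key step exploits the position of C8 between C7–OH and O1 with the C5 methoxy para to it. Before the pyranone is fused, ring A is a mirror-symmetric 2-substituted 5-methoxyresorcinol whose two hydroxyls (future O1 and C7–OH) and two free ring carbons (future C4a and C6) are equivalent, so either mode of annulation gives the same compound.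

## Logic of the disconnections

18 to 17: the two O–allyl bonds on ring B are restored. Ring B must be masked while aldehydes are handled, because a free 2'-hydroxyl would add to the 1,3-dialdehyde. Allyl is the mask that can leave under neutral palladium catalysis, without acid or hydrogen. The forward step must spare the terminal alkene, the lactone and the free C7 phenol.

17 to 16: the C2 carbonyl is taken back to the hemiacetal level. The lactol is what the ring-forming condensation delivers, so the lactone carbon need not be carried as an ester through the C–C bond formation. The forward step must dehydrogenate a hemiacetal next to an electron-rich phenol and three alkenes.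

16 to 8 and 14: C4–C4a and O1–C2 are cut. This separates a symmetric nucleophile (8) from a three-carbon bis-electrophile (14) that already holds the C3–aryl bond. One ring and two bonds form convergently, and regiochemistry is settled by symmetry. The forward step must run under weakly acidic, non-reducing conditions and stop after one condensation.

8 to 6: a methyl ester is placed on one free ring carbon. Without it, the aryl prenyl ether that precedes the rearrangement would present two non-equivalent ortho carbons and would rearrange to a mixture. The ester, chelated by the neighbouring hydroxyl, steers the rearrangement and is then lost as CO2. The forward step is a saponification and decarboxylation that must avoid mineral acid.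

6 to 4: the bond between ring carbon C3 and the quaternary carbon is cut and reconnected as the O–CH2 bond of a prenyl ether. A [3,3] shift with allylic inversion is the most dependable way to put a 1,1-dimethylallyl group ortho to a phenolic oxygen. The forward step must migrate to C3 and not to C5, and the crowded product must survive the heat.

4 to 3 to 1 and 2: the O–CH3 bond and the O–prenyl bond are cut in turn. The three hydroxyls of 1 differ (one free and most acidic, two chelated and equivalent), so two selective mono-alkylations are plausible. Each forward alkylation must stop at one group and occur on oxygen.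

14 to 12: one formyl carbon is removed, leaving an enol ether. The enol-ether carbon is far more nucleophilic than the resorcinol-type ring B, so formylation can be run cold without attack on the ring. The forward step must be chemoselective against ring carbon C5.

12 to 11 to 9 and 10: the enol-ether C=C is cut (Wittig disconnection) and then the two O–allyl bonds, which leads back to 9 and two equivalents of 10, both inexpensive. The forward steps are routine; only the chelated 2-hydroxyl needs warming to alkylate.

## Other disconnections considered

Alternative 1: The cut lies inside ring A, at C8–C8a (coumarin numbering). The acyclic masked triketide A1 (methyl 3-methoxy-7,7-dimethyl-5-oxonona-3,8-dienoate) would be doubly deprotonated. Its methylene next to the quaternary carbon would then attack the ester in a Dieckmann-type Claisen condensation, closing ring A as the resorcinol A2, the same substance as 8.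
- In its favour: the quaternary carbon is fixed in the chain, so there is no regiochemical question, no directing ester to remove and no high-temperature step. On regiochemical certainty and mildness it is the equal or the better of steps 1 to 4.
- Against it: the nucleophilic carbon is a neopentyl-type methylene; the ketone enolate can acylate on oxygen instead of on carbon; and A1 itself needs several steps from an acid carrying the quaternary carbon and an acetoacetate enol ether.
- Comparison: it replaces only the route to 8 and leaves the pyran-forming key step untouched. It is ionic where the chosen plan is pericyclic, and about equal in step count (three to four steps). The chosen plan is preferred because the Claisen regiochemistry is controlled by the chelate, whereas the cyclisation mode of A1 is less predictable.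

Alternative 2: Four bonds of the pyranone are cut at once: C8a–O1, C4a–C4, C3–C4 and O1–C2. CsF would release aryne A4 (3-methoxy-5-(3-methylbut-2-enyloxy)benzyne) from silyl triflate A3 (3-methoxy-5-(3-methylbut-2-enyloxy)-2-(trimethylsilyl)phenyl trifluoromethanesulfonate). N,N-Dimethylformamide would insert its C=O unit across the aryne and the adduct would ring-open. The enolate of arylacetate A5 (methyl 2-[2,4-bis(methoxymethoxy)phenyl]acetate) would then add, the amine would be expelled and lactonisation would give coumarin A6 (3-[2,4-bis(methoxymethoxy)phenyl]-5-methoxy-7-(3-methylbut-2-enyloxy)coumarin).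
- In its favour: it is more convergent and reaches the coumarin oxidation level directly, so no lactol oxidation is needed; on these two points it is better than the chosen plan. The methoxy group next to the aryne should direct the formamide oxygen to the remote aryne carbon, which is the required orientation.
- Against it: A6 carries the prenyl group on O7. The 1,1-dimethylallyl group would still have to be made by a late Claisen rearrangement on the coumarin (C8 against C6), on the most advanced intermediate. A3 needs a multistep preparation, and the methoxymethyl ethers need acid for removal next to the acid-sensitive ortho-(1,1-dimethylallyl)phenol.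
- Comparison: the bond-forming event is shorter, but the precursor is longer and the end-game riskier, so the overall step count is no lower and the hardest problem is postponed.

Alternative 3: The C3=C4 double bond is cut. Low-valent titanium from TiCl4 and zinc would couple the aldehyde carbon and the ketone carbon of the aryl glyoxylate A7 (2-formyl-3-methoxy-6-(2-methylbut-3-en-2-yl)-5-(tert-butyldimethylsilyloxy)phenyl 2-[2,4-bis(tert-butyldimethylsilyloxy)phenyl]-2-oxoacetate) in a McMurry-type reductive coupling. This closes the pyranone as A8, the tris(tert-butyldimethylsilyl) ether of the target.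
- In its favour: the coumarin forms directly with the C3–aryl bond already in place, and one fluoride treatment would finish the synthesis. On end-game simplicity it is the equal of the chosen plan.
- Against it: A7 still needs ring A with the reverse prenyl group, plus a formylation. It also needs acylation of a phenol flanked by a formyl group and a tertiary alkyl group with a labile glyoxylic acid derivative. Lewis-acidic TiCl4 threatens the aryl ester and the silyl ethers, and the coupling may stop at the pinacol stage before deoxygenation.
- Comparison: it is a reductive metal-mediated coupling where the chosen plan is a condensation and electrocyclisation. It does not remove the regiochemical problem of ring A and is longer by several protecting-group and acylation steps.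

Key step: step 8

Remark on the chemistry: 14 is drawn as the dialdehyde although it should exist mainly as its hydrogen-bonded enol, 12 is taken as an E/Z mixture whose isomers converge in step 7, and 1, 2, 9 and 10 are taken to be commercial.

## Route

Step 1
Reactants: 1 methyl 2,4,6-trihydroxybenzoate; 2 prenyl bromide (1-bromo-3-methylbut-2-ene)
Product: 3 methyl 2,6-dihydroxy-4-(3-methylbut-2-enyloxy)benzoate
Conditions: K2CO3 (1.05 equiv), acetone, rt
Reagents that add atoms: none
Why: Williamson etherification; the 4-OH is the only hydroxyl not hydrogen-bonded to the ester and is the most acidic, so one equivalent of base and bromide should alkylate it alone, and the aprotic medium favours O- over C-alkylation.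

Step 2
Reactants: 3 methyl 2,6-dihydroxy-4-(3-methylbut-2-enyloxy)benzoate
Product: 4 methyl 2-hydroxy-6-methoxy-4-(3-methylbut-2-enyloxy)benzoate
Conditions: MeI (1.2 equiv), K2CO3, acetone, 40 °C
Reagents that add atoms: iodomethane, CI
Why: O-methylation of one of two symmetry-equivalent ortho hydroxyls; the remaining hydroxyl is then locked in a strong hydrogen bond to the ester carbonyl, which should stop the reaction at the mono-ether.

Step 3
Reactants: 4 methyl 2-hydroxy-6-methoxy-4-(3-methylbut-2-enyloxy)benzoate
Product: 6 methyl 2,4-dihydroxy-6-methoxy-3-(2-methylbut-3-en-2-yl)benzoate, via ortho-dienone 5 (not isolated)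
Conditions: PhNEt2, 185 °C, sealed tube, Ar
Reagents that add atoms: none
Why: Aromatic Claisen rearrangement, a [3,3] shift that turns the prenyl ether into a C-bound 1,1-dimethylallyl group; the chelate between the 2-OH and the ester carbonyl gives the C3–C4 bond more double-bond character, so migration should go to C3 (between the two oxygens) and not to C5. The racemic dienone 5 enolises at once, which removes its stereocentre.

Step 4
Reactants: 6 methyl 2,4-dihydroxy-6-methoxy-3-(2-methylbut-3-en-2-yl)benzoate
Product: 8 2-(2-methylbut-3-en-2-yl)-5-methoxybenzene-1,3-diol, via benzoic acid 7 (not isolated)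
Conditions: KOH, H2O–DMSO, 100 °C, N2; then AcOH to pH 5, 60 °C
Reagents that add atoms: none
Why: Saponification followed by decarboxylation; 2,4-dihydroxy-6-alkoxybenzoic acids lose CO2 on gentle warming through ipso-protonation of the electron-rich ring. No mineral acid is used, so the ortho-(1,1-dimethylallyl)phenol should not cyclise.

Step 5
Reactants: 9 2,4-dihydroxybenzaldehyde; 10 allyl bromide (3-bromoprop-1-ene)
Product: 11 2,4-bis(allyloxy)benzaldehyde
Conditions: allyl bromide (2.5 equiv in all), K2CO3 (3 equiv), DMF, 60 °C
Reagents that add atoms: allyl bromide (second equivalent), C=CCBr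
Why: Twofold Williamson etherification that consumes two equivalents of 10, one for each phenolic oxygen, with warming to alkylate the hydrogen-bonded 2-OH; allyl is chosen because it survives base, POCl3 and the later oxidant and can be removed without acid or hydrogen.

Step 6
Reactants: 11 2,4-bis(allyloxy)benzaldehyde
Product: 12 2,4-bis(allyloxy)-1-(2-methoxyethenyl)benzene (E/Z mixture)
Conditions: MeOCH2PPh3Cl, KOtBu, THF, 0 °C to rt
Reagents that add atoms: (methoxymethyl)triphenylphosphonium chloride, COC[P+](c1ccccc1)(c1ccccc1)c1ccccc1.[Cl-]
Why: Wittig reaction with the methoxymethyl ylide gives the homologated enol ether; both alkene isomers lead to the same product in step 7, and aryl allyl ethers are stable to KOtBu at this temperature.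

Step 7
Reactants: 12 2,4-bis(allyloxy)-1-(2-methoxyethenyl)benzene
Product: 14 2-[2,4-bis(allyloxy)phenyl]malonaldehyde, via methoxyallylidene iminium salt 13 (not isolated)
Conditions: POCl3 (1.3 equiv), DMF, 0 °C to rt; then 2 M NaOH, 60 °C; then 1 M HCl to pH 3, 0 °C
Reagents that add atoms: N,N-dimethylformamide, CN(C)C=O (formyl carbon); water, O (both aldehyde oxygens)
Why: Vilsmeier–Haack formylation of an enol ether, the usual entry to 2-substituted malonaldehydes; the aryl-bearing enol-ether carbon is far more nucleophilic than ring carbon C5, so the chloroiminium ion should be consumed in the cold before the ring reacts, and the cationic salt 13 then deactivates the ring. Aqueous NaOH hydrolyses the iminium and the vinylogous ester, and brief cold acidification frees 14 without touching the allyl ethers.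

Step 8
Reactants: 8 2-(2-methylbut-3-en-2-yl)-5-methoxybenzene-1,3-diol; 14 2-[2,4-bis(allyloxy)phenyl]malonaldehyde
Product: 16 3-[2,4-bis(allyloxy)phenyl]-5-methoxy-8-(2-methylbut-3-en-2-yl)-2H-chromene-2,7-diol (racemic at C2), via ortho-quinone methide enol 15 (not isolated)
Conditions: 8 (1.0 equiv), 14 (1.05 equiv), pyrrolidine (0.2 equiv), AcOH (1.0 equiv), toluene, 70 °C; pH 6 phosphate buffer work-up
Reagents that add atoms: none
Why: Pyrrolidinium acetate converts the enol-aldehyde 14 into a 3-hydroxyallylidene iminium ion, whose iminium carbon is attacked by one of the two equivalent free ring carbons of 8 (future C4a); loss of pyrrolidine gives the ortho-quinone methide enol 15, a 1-oxatriene (O1, C8a, C4a, C4, C3, C2). The pyran ring closes by thermal disrotatory oxa-6π electrocyclisation, which forms O1–C2 and restores the aromaticity of ring A; ring–chain tautomerism of the equivalent hydroxyaryl enal leads to the same lactol. The closest known reaction types are the amine-salt-promoted chromene annulation of resorcinols with enals and the condensation of arylmalonaldehydes with phenols to 3-arylbenzopyran derivatives. The only new stereocentre, the hemiacetal carbon C2, is under no control, should form as the racemate and is erased in step 9. Regiochemistry needs no control, because the mirror symmetry of 8 makes both hydroxyls and both free carbons equivalent and the carbon between the hydroxyls is blocked. Mono-condensation should be secured by near-equimolar amounts and by the lower nucleophilicity of ring A once it is conjugated with the new heterocycle. A secondary amine is chosen because a 1,2-diamine salt could be trapped by the 1,3-dialdehyde as a stable dihydrodiazepinium ion. The acetate buffer is too weak an acid to add the phenol to the 1,1-dimethylallyl alkene, and the allyl ethers are far below the temperature of an aromatic Claisen rearrangement.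

Step 9
Reactants: 16 3-[2,4-bis(allyloxy)phenyl]-5-methoxy-8-(2-methylbut-3-en-2-yl)-2H-chromene-2,7-diol
Product: 17 3-[2,4-bis(allyloxy)phenyl]-7-hydroxy-5-methoxy-8-(2-methylbut-3-en-2-yl)-2H-chromen-2-one
Conditions: Ag2CO3 on Celite (3 equiv), toluene, 80 °C, dark
Reagents that add atoms: none
Why: Oxidation of a lactol to a lactone by Ag2CO3 on Celite, a neutral heterogeneous oxidant for which lactols are among the fastest substrates. Loss of the C7 phenolic hydrogen and the C2 hydrogen would give the quinonoid tautomer of the same 7-hydroxycoumarin, so oxidation starting at the phenol is expected to converge on 17. Any open-chain enal should equilibrate through 15 and drain through the lactol.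

Step 10
Reactants: 17 3-[2,4-bis(allyloxy)phenyl]-7-hydroxy-5-methoxy-8-(2-methylbut-3-en-2-yl)-2H-chromen-2-one
Product: 18 3-(2,4-dihydroxyphenyl)-7-hydroxy-5-methoxy-8-(2-methylbut-3-en-2-yl)-2H-chromen-2-one (target)
Conditions: Pd(PPh3)4 (5 mol %), morpholine (10 equiv), THF, rt
Reagents that add atoms: none
Why: Tsuji–Trost deallylation; zerovalent palladium ionises both aryl allyl ethers to π-allyl complexes, which morpholine captures irreversibly. The 1,1-dimethylallyl group has no leaving group and the lactone is stable to the amine at room temperature, so both should be untouched.

## Compound list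

1 | methyl 2,4,6-trihydroxybenzoate | COC(=O)c1c(O)cc(O)cc1O | starting material
2 | prenyl bromide (1-bromo-3-methylbut-2-ene) | CC(C)=CCBr | starting material
3 | methyl 2,6-dihydroxy-4-(3-methylbut-2-enyloxy)benzoate | COC(=O)c1c(O)cc(OCC=C(C)C)cc1O | intermediate
4 | methyl 2-hydroxy-6-methoxy-4-(3-methylbut-2-enyloxy)benzoate | COC(=O)c1c(O)cc(OCC=C(C)C)cc1OC | intermediate
5 | methyl 2-hydroxy-6-methoxy-3-(2-methylbut-3-en-2-yl)-4-oxocyclohexa-1,5-diene-1-carboxylate (racemic ortho-dienone, not isolated) | COC(=O)C1=C(O)C(C(C)(C)C=C)C(=O)C=C1OC | intermediate
6 | methyl 2,4-dihydroxy-6-methoxy-3-(2-methylbut-3-en-2-yl)benzoate | COC(=O)c1c(O)c(C(C)(C)C=C)c(O)cc1OC | intermediate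
7 | 2,4-dihydroxy-6-methoxy-3-(2-methylbut-3-en-2-yl)benzoic acid (not isolated) | OC(=O)c1c(O)c(C(C)(C)C=C)c(O)cc1OC | intermediate
8 | 2-(2-methylbut-3-en-2-yl)-5-methoxybenzene-1,3-diol | C=CC(C)(C)c1c(O)cc(OC)cc1O | intermediate
9 | 2,4-dihydroxybenzaldehyde | O=Cc1ccc(O)cc1O | starting material
10 | allyl bromide (3-bromoprop-1-ene) | C=CCBr | starting material
11 | 2,4-bis(allyloxy)benzaldehyde | O=Cc1ccc(OCC=C)cc1OCC=C | intermediate
12 | 2,4-bis(allyloxy)-1-(2-methoxyethenyl)benzene (E/Z mixture) | COC=Cc1ccc(OCC=C)cc1OCC=C | intermediate
13 | N-{2-[2,4-bis(allyloxy)phenyl]-3-methoxyprop-2-enylidene}-N-methylmethanaminium dichlorophosphate (not isolated) | COC=C(C=[N+](C)C)c1ccc(OCC=C)cc1OCC=C.[O-]P(=O)(Cl)Cl | intermediate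
14 | 2-[2,4-bis(allyloxy)phenyl]malonaldehyde | O=CC(C=O)c1ccc(OCC=C)cc1OCC=C | intermediate
15 | (6Z)-6-{2-[2,4-bis(allyloxy)phenyl]-3-hydroxyprop-2-enylidene}-3-hydroxy-5-methoxy-2-(2-methylbut-3-en-2-yl)cyclohexa-2,4-dienone (ortho-quinone methide enol, enol geometry open, not isolated) | O=C1C(C(C)(C)C=C)=C(O)C=C(OC)/C1=C/C(=CO)c1ccc(OCC=C)cc1OCC=C | intermediate
16 | 3-[2,4-bis(allyloxy)phenyl]-5-methoxy-8-(2-methylbut-3-en-2-yl)-2H-chromene-2,7-diol (racemic at C2) | C=CC(C)(C)c1c(O)cc(OC)c2C=C(c3ccc(OCC=C)cc3OCC=C)C(O)Oc12 | intermediate
17 | 3-[2,4-bis(allyloxy)phenyl]-7-hydroxy-5-methoxy-8-(2-methylbut-3-en-2-yl)-2H-chromen-2-one | C=CC(C)(C)c1c(O)cc(OC)c2cc(-c3ccc(OCC=C)cc3OCC=C)c(=O)oc12 | intermediate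
18 | 3-(2,4-dihydroxyphenyl)-7-hydroxy-5-methoxy-8-(2-methylbut-3-en-2-yl)-2H-chromen-2-one | C=CC(C)(C)c1c(O)cc(OC)c2cc(-c3ccc(O)cc3O)c(=O)oc12 | target

## Step count and least certain steps

Total: 10 steps. Longest linear sequence: 7 steps (steps 1 to 4, then 8 to 10); the three-step branch (steps 5 to 7) joins at step 8.

Step 8 (key step). The most likely trouble is a stalled or overrunning condensation. The vinylogous-acid character of 14 lowers its electrophilicity whenever it is deprotonated or parked as an enaminal. The product can also partition between the lactol, the ring-opened enal and a dehydrated quinonoid form, or add a second nucleophile at C4. The fallback forms C3–C4 instead of C4–C4a, sets out from 8 and 12 and returns at 16. Ortho-formylation of 8 with paraformaldehyde, MgCl2 and Et3N in MeCN should give 2,4-dihydroxy-6-methoxy-3-(2-methylbut-3-en-2-yl)benzaldehyde F1; symmetry again leaves one possible product and no acid is present. Mild aqueous acid hydrolysis of the enol ether 12 should give 2-[2,4-bis(allyloxy)phenyl]acetaldehyde F2. A pyrrolidine-catalysed crossed aldol condensation of F2 (as its enamine) with F1, followed by ring–chain closure of the resulting hydroxyaryl enal, should give 16.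

Step 3. The risks are partial migration to C5 if the chelate control is incomplete, thermal loss of the prenyl group, and secondary rearrangement or cyclisation of the crowded ortho-(1,1-dimethylallyl)phenol at 185 °C. The fallback removes the regiochemical choice, sets out from 3 and returns at 8. Claisen rearrangement of the symmetric ether 3, whose two ortho carbons are equivalent, should give methyl 2,4,6-trihydroxy-3-(2-methylbut-3-en-2-yl)benzoate F3. Saponification to 2,4,6-trihydroxy-3-(2-methylbut-3-en-2-yl)benzoic acid F4 (not isolated) and decarboxylation should give 2-(2-methylbut-3-en-2-yl)benzene-1,3,5-triol F5. Mitsunobu methylation (MeOH, PPh3, DIAD, one equivalent) should then select the single hydroxyl not flanked by the tertiary alkyl group and give 8.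

Step 9. The risks are one-electron oxidation of ring A leading to oxidative coupling on the silver surface, and slow turnover if much of the material sits as the ring-opened (E)-enal. The fallback oxidises the aldehyde tautomer instead of the hemiacetal, sets out from 16 and returns at 17. Chlorite oxidation (NaClO2, NaH2PO4, 2-methylbut-2-ene, t-BuOH–H2O) should give (Z)-2-[2,4-bis(allyloxy)phenyl]-3-[2,4-dihydroxy-6-methoxy-3-(2-methylbut-3-en-2-yl)phenyl]prop-2-enoic acid F6, which should lactonise spontaneously to 17.

Step 4. The risk is sluggish acyl substitution at an ester flanked by two ortho substituents and deactivated by phenoxide donation, so that long heating in alkali exposes the electron-rich polyphenoxide to air oxidation. The fallback cleaves the ester at the methyl–oxygen bond instead, sets out from 6 and returns at 8. LiI in EtOAc at reflux should give the lithium salt of 7 by SN2 attack at the methyl group; acidification with AcOH and gentle warming should then give 8. No new compound is formed (F0).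

Step 1. The risks are C-prenylation of the ambident phenoxide and a second O-alkylation. The fallback activates the alcohol instead of forming a phenoxide, sets out from 1 and returns at 3. Mitsunobu etherification with 3-methylbut-2-en-1-ol, PPh3 and DIAD in THF should alkylate only the free, most acidic 4-OH, since no carbon nucleophile is generated. No new compound is formed (F0).

## Further compounds

F1 | step 8 | 2,4-dihydroxy-6-methoxy-3-(2-methylbut-3-en-2-yl)benzaldehyde | C=CC(C)(C)c1c(O)cc(OC)c(C=O)c1O
F2 | step 8 | 2-[2,4-bis(allyloxy)phenyl]acetaldehyde | O=CCc1ccc(OCC=C)cc1OCC=C
F3 | step 3 | methyl 2,4,6-trihydroxy-3-(2-methylbut-3-en-2-yl)benzoate | COC(=O)c1c(O)cc(O)c(C(C)(C)C=C)c1O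
F4 | step 3 | 2,4,6-trihydroxy-3-(2-methylbut-3-en-2-yl)benzoic acid | OC(=O)c1c(O)cc(O)c(C(C)(C)C=C)c1O
F5 | step 3 | 2-(2-methylbut-3-en-2-yl)benzene-1,3,5-triol | C=CC(C)(C)c1c(O)cc(O)cc1O
F6 | step 9 | (Z)-2-[2,4-bis(allyloxy)phenyl]-3-[2,4-dihydroxy-6-methoxy-3-(2-methylbut-3-en-2-yl)phenyl]prop-2-enoic acid | OC(=O)/C(c1ccc(OCC=C)cc1OCC=C)=C\c1c(O)c(C(C)(C)C=C)c(O)cc1OC
F0 | step 4 | none | none
F0 | step 1 | none | none
A1 | alternative 1 | methyl 3-methoxy-7,7-dimethyl-5-oxonona-3,8-dienoate | COC(=O)CC(OC)=CC(=O)CC(C)(C)C=C
A2 | alternative 1 | 2-(2-methylbut-3-en-2-yl)-5-methoxybenzene-1,3-diol (identical with 8) | C=CC(C)(C)c1c(O)cc(OC)cc1O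
A3 | alternative 2 | 3-methoxy-5-(3-methylbut-2-enyloxy)-2-(trimethylsilyl)phenyl trifluoromethanesulfonate | COc1cc(OCC=C(C)C)cc(OS(=O)(=O)C(F)(F)F)c1[Si](C)(C)C
A4 | alternative 2 | 3-methoxy-5-(3-methylbut-2-enyloxy)benzyne | COC1=CC(OCC=C(C)C)=CC#C1
A5 | alternative 2 | methyl 2-[2,4-bis(methoxymethoxy)phenyl]acetate | COCOc1ccc(CC(=O)OC)c(OCOC)c1
A6 | alternative 2 | 3-[2,4-bis(methoxymethoxy)phenyl]-5-methoxy-7-(3-methylbut-2-enyloxy)coumarin | COCOc1ccc(-c2cc3c(OC)cc(OCC=C(C)C)cc3oc2=O)c(OCOC)c1
A7 | alternative 3 | 2-formyl-3-methoxy-6-(2-methylbut-3-en-2-yl)-5-(tert-butyldimethylsilyloxy)phenyl 2-[2,4-bis(tert-butyldimethylsilyloxy)phenyl]-2-oxoacetate | C=CC(C)(C)c1c(O[Si](C)(C)C(C)(C)C)cc(OC)c(C=O)c1OC(=O)C(=O)c1ccc(O[Si](C)(C)C(C)(C)C)cc1O[Si](C)(C)C(C)(C)C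
A8 | alternative 3 | 3-[2,4-bis(tert-butyldimethylsilyloxy)phenyl]-7-(tert-butyldimethylsilyloxy)-5-methoxy-8-(2-methylbut-3-en-2-yl)-2H-chromen-2-one | C=CC(C)(C)c1c(O[Si](C)(C)C(C)(C)C)cc(OC)c2cc(-c3ccc(O[Si](C)(C)C(C)(C)C)cc3O[Si](C)(C)C(C)(C)C)c(=O)oc12
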